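## Structural features

The target is a germacranolide: a ten-membered carbocycle C1–C10 with a Z trisubstituted C1=C10 alkene (methyl C14 on C10) and an E trisubstituted C4=C5 alkene (methyl C15 on C4). An α-methylene-γ-butyrolactone (O–C6–C7–C11(=C13)–C12=O) is fused across C6–C7. H6 and the tertiary 7-OH lie on the same face, so C5 and C8 are cis on the lactone. C6 to C9 are four contiguous oxygenated stereocentres (6S,7S,8S,9R): the lactone oxygen, a fully substituted carbinol, a free secondary alcohol and the angelate. The fragile groups are the exocyclic methylene lactone (Michael and radical acceptor), the Z angelate (isomerises to the tiglate and can migrate to O8), the 1,5-diene in a medium ring (Cope and transannular reactions), and the γ-lactone, which can shift from O6 to O8. The real difficulty is closing the strained (1(10)Z,4E)-cyclodecadiene while placing a hindered Z ester on C9 only. The key step exploits the fact that C9 is an sp3 carbon carrying the acyloxy oxygen and is bonded to sp2 C10 of the Z alkene. C9 can therefore arrive as an aldehyde that has taken up angeloyl chloride, and C10 as a (Z)-alkenyl iodide.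

## Logic of the disconnections

**29 to 28.** Only the two O–Si bonds at O7 and O8 are cut, so the last step is a deprotection. The forward step must use fluoride under buffered, non-basic conditions so that the ester stays on O9 and the lactone stays on O6.

**28 to 27.** The C9–C10 bond is cut, opening the ten-membered ring. C10 becomes an alkenyl iodide and C9 a 1-chloroalkyl ester that already carries the angelate. This removes the ring, one stereocentre and the late esterification in one cut. The forward step must join two electrophiles within one molecule, keep the Z geometry, and set C9 from an epimer mixture.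

**27 to 24 and 26; 26 to 25.** The C9–Cl and C9–O(acyl) bonds are cut, which is the reverse of adding an acid chloride across a C=O bond. No hindered alcohol is ever esterified. The forward demand is a Lewis acid mild enough for two silyl ethers and a Z acid chloride made without acid.

**24 to 23 to 22.** The C9 carbonyl is traced to a primary triethylsilyl ether and the O7 and O8 silyl groups to free hydroxyls. The tertiary O7 carries triethylsilyl and not trimethylsilyl, because the group must survive an oxidation that releases HCl and a ZnCl2 step. The forward demand is that the oxidation distinguishes the primary silyl ether from the other two.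

**22 to 21 to 20.** The O–C6 lactone bond is cut back to an epoxide opened by the tert-butyl ester, and the epoxide back to the C6=C7 alkene. This removes C6 and C7 as stereocentres and turns the ring into an acyclic dienyl ester. The forward demands are epoxidation of one alkene out of four on the face erythro to the C8 carbinol, and opening at C6 with inversion.

**20 to 19 to 18.** Only protecting-group bonds are cut: C8 and C9 are tied in an acetonide. It comes from the chiral pool and lets the C1 end be oxidised while no other hydroxyl is free.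

**18 to 13 and 14; 13 to 12.** The C1=C10 bond is cut (Wittig). The alkenyl iodide is introduced only after all palladium steps, so that no second alkenyl halide competes. The forward demand is Z selectivity.

**12 to 11 and 9; 9 to 7; 11 to 10.** The C7–C11 bond is cut (Stille), and the C7–Sn and C6–H bonds back to an alkyne. The forward demand is syn addition with tin on C7, which fixes C5 cis to C8 as the epoxide route requires.

**10 to 3 and 6; 3 to 1; 6 to 4.** The C5–C6 bond is cut (Sonogashira). 3 carries C1–C5 with the E alkene from a carboalumination, and 6 carries C6–C9 with the C8 centre from the chiral pool.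

## Other disconnections considered

**Alternative 1:** Here C6–C10 and C14 are carried as a furan. Furyl carbinol A2 is oxidised with N-bromosuccinimide in NaHCO3-buffered aqueous THF (Achmatowicz), and the C6 hydroxyl recloses on C10 to give pyranone A1.

- In its favour: the step is among the most dependable oxidative rearrangements, runs on scale, and starts from a cheap furan. The C6 centre can be set by catalyst control when A2 is made. On robustness of the key step this alternative is better than the chosen plan.
- Against it here: A1 contains no carbocycle. The C7–C11 bond (acrylate anion equivalent adding to the C7 ketone with face control) and the C1–C10 bond (a Z trisubstituted alkene made at a former ketal carbon while closing the ten-membered ring) remain open. The C8=C9 alkene of A1 is cis, so syn dihydroxylation would give the erythro 8,9-diol, whereas the target is threo. The angelate would still have to be put on O9 beside a free O8.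
- Comparison: the mechanism is polar and well understood, against an untested radical–organometallic ring closure in the chosen plan. On structure, A1 fixes one of four stereocentres and postpones ring closure. On step economy, A1 is short to make, but the remaining tasks would probably need more steps than the whole chosen route.

**Alternative 2:** The C6–C7 bond is cut. Thirteen-membered bis-allylic ether A4 is deprotonated at C6 with lithium diisopropylamide. The carbanion attacks C7 as the O–C13 bond breaks ([2,3]-Wittig), giving ten-membered carbinol A3 with the quaternary C7 ether and the C11=C13 methylene.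

- In its favour: one concerted step forms the C6–C7 bond, both stereocentres and the exocyclic methylene. The ring closure that precedes it makes a thirteen-membered ring, which is easier than a ten-membered one. On predictability of the ring-forming event this alternative is equal to or better than the chosen plan.
- Against it here: C7 of A4 is a fully substituted, electron-rich enol ether carbon, a poor terminus for the carbanion. Deprotonation at C13 and a [1,2] shift compete. The C6/C7 relationship depends on the enol ether geometry and on a transannular transition state that cannot be predicted with confidence.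
- After A3, C12 must be oxidised and lactonised, the C7 ether removed with acid, and O9 acylated selectively beside O8, since the angelate cannot pass through the amide base.
- Comparison: the concerted mechanism is cleaner than the chosen one. On structure, A3 lacks the lactone and the ester. On step economy it is clearly longer.

**Alternative 3:** The C4–C9 bond of trans-fused octalin A6 is cut. Its C9 alkoxide (potassium tert-butoxide) fragments with loss of the C5 mesylate (Grob) to give cyclodecadienone A5.

- In its favour: fragmentation of 1,3-diol monosulfonates is the classical, stereospecific entry to (E)-cyclodecenones. The Z C1=C10 alkene is fixed beforehand in a six-membered ring, and no high dilution is needed. On reliability of ring formation and alkene geometry it is better than the chosen plan.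
- Against it here: A6 needs six stereocentres, two of them quaternary. The chair that aligns the C5–O bond with the C4–C9 bond forces either the angular methyl against the 6-silyloxy group or the C11 unit against the C9 oxygen.
- A5 still needs reduction of a cross-conjugated ketone to 9R in a mobile ring, angeloylation of that hindered alcohol, oxidation of C12 with lactonisation onto O6, and acetonide removal without acyl migration. The dienone is also prone to transannular reactions.
- Comparison: the mechanism is better precedented. On structure, the stereocentres are bought at the price of a congested bicycle. On step economy, four or more steps follow the fragmentation against one in the chosen plan.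

Key step: step 17

Remark: atoms carry germacrane numbers throughout; CIP descriptors of intermediates change with the substituents, while the spatial arrangement at C6, C7 and C8 stays that of the target.

## Route

Step 1
Reactants: 1 pent-4-yn-1-ol
Product: 3 (E)-5-iodo-4-methylpent-4-en-1-ol, via alkenylalane 2 (not isolated)
Conditions: Me3Al (3 equiv), Cp2ZrCl2 (0.25 equiv), CH2Cl2, 0 °C to rt; then I2, THF, −30 to 0 °C
Reagents that add atoms: trimethylaluminium C[Al](C)C; iodine II
Why: Zirconium-catalysed carboalumination (Negishi) adds methyl and aluminium syn across the terminal alkyne with aluminium on the terminal carbon, and iodinolysis with retention gives the E iodide that becomes C4=C5.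

Step 2
Reactants: 4 [(4R)-2,2-dimethyl-1,3-dioxolan-4-yl]methanol
Product: 6 (4R)-4-ethynyl-2,2-dimethyl-1,3-dioxolane, via aldehyde 5 (not isolated)
Conditions: (COCl)2, DMSO, Et3N, CH2Cl2, −78 to 0 °C; then MeOH, K2CO3, dimethyl (1-diazo-2-oxopropyl)phosphonate, 0 °C to rt
Reagents that add atoms: dimethyl (1-diazo-2-oxopropyl)phosphonate CC(=O)C(=[N+]=[N-])P(=O)(OC)OC
Why: Swern oxidation followed by Ohira–Bestmann (Seyferth–Gilbert) homologation under conditions mild enough for the α-alkoxy centre; the labile aldehyde is used in solution, and the chiral-pool centre becomes C8.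

Step 3
Reactants: 7 tert-butyl prop-2-enoate
Product: 9 tert-butyl 2-bromoprop-2-enoate, via dibromide 8 (not isolated)
Conditions: Br2, CH2Cl2, 0 °C; then Et3N, 0 °C to rt
Reagents that add atoms: bromine BrBr
Why: Bromine addition and base-induced loss of HBr through the acidic α-hydrogen is the standard route to 2-bromoacrylates; the product is kept cold and used promptly.

Step 4
Reactants: 3 (E)-5-iodo-4-methylpent-4-en-1-ol; 6 (4R)-4-ethynyl-2,2-dimethyl-1,3-dioxolane
Product: 10 (4E)-7-[(4R)-2,2-dimethyl-1,3-dioxolan-4-yl]-4-methylhept-4-en-6-yn-1-ol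
Conditions: PdCl2(PPh3)2 (3 mol%), CuI (6 mol%), Et3N, THF, rt
Reagents that add atoms: none
Why: Sonogashira coupling forms C5–C6 with retention of the E iodide geometry and tolerates the free hydroxyl and the acetal.

Step 5
Reactants: 10 (4E)-7-[(4R)-2,2-dimethyl-1,3-dioxolan-4-yl]-4-methylhept-4-en-6-yn-1-ol
Product: 11 (4E,6E)-7-[(4S)-2,2-dimethyl-1,3-dioxolan-4-yl]-4-methyl-7-(tributylstannyl)hepta-4,6-dien-1-ol
Conditions: Bu3SnH (1.2 equiv, slow addition), PdCl2(PPh3)2 (3 mol%), THF, 0 °C
Reagents that add atoms: tributyltin hydride CCCC[SnH](CCCC)CCCC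
Why: Palladium-catalysed hydrostannation is a syn addition; tin is expected on C7, next to the oxygenated C8 and remote from the conjugated alkene, so H6 ends cis to tin and C5 cis to C8.

Step 6
Reactants: 11 (4E,6E)-7-[(4S)-2,2-dimethyl-1,3-dioxolan-4-yl]-4-methyl-7-(tributylstannyl)hepta-4,6-dien-1-ol; 9 tert-butyl 2-bromoprop-2-enoate
Product: 12 tert-butyl (3Z,5E)-3-[(4R)-2,2-dimethyl-1,3-dioxolan-4-yl]-9-hydroxy-6-methyl-2-methylidenenona-3,5-dienoate
Conditions: Pd(PPh3)4 (5 mol%), CuI (10 mol%), CsF (2 equiv), DMF, 40 °C
Reagents that add atoms: none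
Why: Stille coupling forms C7–C11 with retention at the alkenyl tin; copper and fluoride speed up the hindered stannane, and the bulky ester and the C8 branch disfavour the s-cis diene needed for Diels–Alder dimerisation.

Step 7
Reactants: 12 tert-butyl (3Z,5E)-3-[(4R)-2,2-dimethyl-1,3-dioxolan-4-yl]-9-hydroxy-6-methyl-2-methylidenenona-3,5-dienoate
Product: 13 tert-butyl (3Z,5E)-3-[(4R)-2,2-dimethyl-1,3-dioxolan-4-yl]-6-methyl-2-methylidene-9-oxonona-3,5-dienoate
Conditions: Dess–Martin periodinane, NaHCO3, CH2Cl2, 0 °C to rt
Reagents that add atoms: none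
Why: Dess–Martin oxidation of the only free hydroxyl; the buffer protects the acetal and the diene.

Step 8
Reactants: 13 tert-butyl (3Z,5E)-3-[(4R)-2,2-dimethyl-1,3-dioxolan-4-yl]-6-methyl-2-methylidene-9-oxonona-3,5-dienoate; 14 ethyltriphenylphosphonium bromide
Product: 18 tert-butyl (3Z,5E,9Z)-3-[(4R)-2,2-dimethyl-1,3-dioxolan-4-yl]-10-iodo-6-methyl-2-methylideneundeca-3,5,9-trienoate, via ethylidene ylide 15 (not isolated), via iodophosphonium salt 16 (not isolated), via iodo ylide 17 (not isolated)
Conditions: 14, nBuLi, THF, 0 °C; I2, −78 °C; NaN(SiMe3)2, −78 to −20 °C; 13, −78 °C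
Reagents that add atoms: iodine II
Why: Wittig olefination with the α-iodo ylide (Stork–Zhao type) gives the Z 2-iodoalkene under kinetic control; at −78 °C the aldehyde reacts far faster than the hindered 2-substituted acrylate, and the iodide is introduced only now because all palladium steps are over.

Step 9
Reactants: 18 tert-butyl (3Z,5E,9Z)-3-[(4R)-2,2-dimethyl-1,3-dioxolan-4-yl]-10-iodo-6-methyl-2-methylideneundeca-3,5,9-trienoate
Product: 19 tert-butyl (3Z,5E,9Z)-3-[(1R)-1,2-dihydroxyethyl]-10-iodo-6-methyl-2-methylideneundeca-3,5,9-trienoate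
Conditions: AcOH/H2O (4:1), 40 °C
Reagents that add atoms: none
Why: Mild acid hydrolysis of a terminal isopropylidene acetal; the tert-butyl ester and the alkenyl iodide are stable to aqueous acetic acid.

Step 10
Reactants: 19 tert-butyl (3Z,5E,9Z)-3-[(1R)-1,2-dihydroxyethyl]-10-iodo-6-methyl-2-methylideneundeca-3,5,9-trienoate
Product: 20 tert-butyl (3Z,5E,9Z)-3-[(1R)-1-hydroxy-2-(triethylsilyloxy)ethyl]-10-iodo-6-methyl-2-methylideneundeca-3,5,9-trienoate
Conditions: Et3SiCl (1.05 equiv), imidazole, CH2Cl2, −40 °C
Reagents that add atoms: chlorotriethylsilane CC[Si](Cl)(CC)CC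
Why: Silylation of the primary over the secondary allylic hydroxyl at low temperature; the C8 hydroxyl stays free to direct the epoxidation, and O9 is blocked so that it cannot attack the epoxide later.

Step 11
Reactants: 20 tert-butyl (3Z,5E,9Z)-3-[(1R)-1-hydroxy-2-(triethylsilyloxy)ethyl]-10-iodo-6-methyl-2-methylideneundeca-3,5,9-trienoate
Product: 21 tert-butyl 2-[(2S,3R)-2-[(1S)-1-hydroxy-2-(triethylsilyloxy)ethyl]-3-[(1E,5Z)-6-iodo-2-methylhepta-1,5-dien-1-yl]oxiran-2-yl]prop-2-enoate
Conditions: Ti(OiPr)4 (1.0 equiv), L-(+)-diisopropyl tartrate (1.2 equiv), tBuOOH (2 equiv), 4 Å MS, CH2Cl2, −20 °C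
Reagents that add atoms: tert-butyl hydroperoxide CC(C)(C)OO
Why: Sharpless epoxidation is hydroxyl-directed, so of the four alkenes only C6=C7 reacts; for this C8 configuration the L-(+)-tartrate face is the erythro face (matched pair), which 1,2-allylic strain with the C7 acrylate also favours, and this sets C7 and the epoxide carbon C6.

Step 12
Reactants: 21 tert-butyl 2-[(2S,3R)-2-[(1S)-1-hydroxy-2-(triethylsilyloxy)ethyl]-3-[(1E,5Z)-6-iodo-2-methylhepta-1,5-dien-1-yl]oxiran-2-yl]prop-2-enoate
Product: 22 (4S,5S)-4-hydroxy-4-[(1S)-1-hydroxy-2-(triethylsilyloxy)ethyl]-5-[(1E,5Z)-6-iodo-2-methylhepta-1,5-dien-1-yl]-3-methylideneoxolan-2-one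
Conditions: camphorsulfonic acid (0.1 equiv), CH2Cl2, −20 to 0 °C
Reagents that add atoms: none
Why: Acid-promoted lactonisation of an epoxy tert-butyl ester: the ester carbonyl opens the activated allylic C6–O bond from the rear (5-endo, inversion at C6) and the tert-butyl group leaves as isobutene, giving the lactone oxygen trans to the 7-OH.

Step 13
Reactants: 22 (4S,5S)-4-hydroxy-4-[(1S)-1-hydroxy-2-(triethylsilyloxy)ethyl]-5-[(1E,5Z)-6-iodo-2-methylhepta-1,5-dien-1-yl]-3-methylideneoxolan-2-one
Product: 23 (4R,5S)-4-[(1S)-1,2-bis(triethylsilyloxy)ethyl]-5-[(1E,5Z)-6-iodo-2-methylhepta-1,5-dien-1-yl]-3-methylidene-4-(triethylsilyloxy)oxolan-2-one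
Conditions: Et3SiOTf (3 equiv), 2,6-lutidine, CH2Cl2, −78 to 0 °C
Reagents that add atoms: triethylsilyl trifluoromethanesulfonate CC[Si](CC)(CC)OS(=O)(=O)C(F)(F)F
Why: The silyl triflate silylates the secondary and the tertiary hydroxyl in one operation; early protection of O8 also blocks lactone migration to O8.

Step 14
Reactants: 23 (4R,5S)-4-[(1S)-1,2-bis(triethylsilyloxy)ethyl]-5-[(1E,5Z)-6-iodo-2-methylhepta-1,5-dien-1-yl]-3-methylidene-4-(triethylsilyloxy)oxolan-2-one
Product: 24 (2R)-2-[(2S,3R)-2-[(1E,5Z)-6-iodo-2-methylhepta-1,5-dien-1-yl]-4-methylidene-5-oxo-3-(triethylsilyloxy)oxolan-3-yl]-2-(triethylsilyloxy)acetaldehyde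
Conditions: (COCl)2 (4 equiv), DMSO (8 equiv), CH2Cl2, −78 to −40 °C; Et3N, −78 to 0 °C
Reagents that add atoms: none
Why: Under Swern conditions a primary triethylsilyl ether is cleaved and oxidised directly to the aldehyde while secondary and tertiary triethylsilyl ethers remain, so no separate deprotection is needed; the crude aldehyde is used at once to avoid epimerisation at C8.

Step 15
Reactants: 25 (2Z)-2-methylbut-2-enoic acid
Product: 26 (2Z)-2-methylbut-2-enoyl chloride
Conditions: 1-chloro-N,N,2-trimethylprop-1-en-1-amine (1.05 equiv), CH2Cl2, 0 °C; used as solution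
Reagents that add atoms: 1-chloro-N,N,2-trimethylprop-1-en-1-amine CC(C)=C(Cl)N(C)C
Why: The chloroenamine converts the acid to its chloride under neutral conditions without free HCl or heat, which are what isomerise the Z acid to the E series.

Step 16
Reactants: 24 (2R)-2-[(2S,3R)-2-[(1E,5Z)-6-iodo-2-methylhepta-1,5-dien-1-yl]-4-methylidene-5-oxo-3-(triethylsilyloxy)oxolan-3-yl]-2-(triethylsilyloxy)acetaldehyde; 26 (2Z)-2-methylbut-2-enoyl chloride
Product: 27 (2R)-1-chloro-2-[(2S,3R)-2-[(1E,5Z)-6-iodo-2-methylhepta-1,5-dien-1-yl]-4-methylidene-5-oxo-3-(triethylsilyloxy)oxolan-3-yl]-2-(triethylsilyloxy)ethyl (2Z)-2-methylbut-2-enoate (both C1 epimers)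
Conditions: ZnCl2 (10 mol%), CH2Cl2, −20 to 0 °C; filtered cold and used directly
Reagents that add atoms: none
Why: Lewis acid-catalysed addition of an acyl chloride across an aldehyde C=O is the standard route to 1-chloroalkyl esters; the C9 epimer ratio does not matter because both converge in the next step.

Step 17
Reactants: 27 (2R)-1-chloro-2-[(2S,3R)-2-[(1E,5Z)-6-iodo-2-methylhepta-1,5-dien-1-yl]-4-methylidene-5-oxo-3-(triethylsilyloxy)oxolan-3-yl]-2-(triethylsilyloxy)ethyl (2Z)-2-methylbut-2-enoate
Product: 28 (3aR,4S,5R,6Z,10E,11aS)-6,10-dimethyl-3-methylidene-2-oxo-3a,4-bis(triethylsilyloxy)-2,3,3a,4,5,8,9,11a-octahydrocyclodeca[b]furan-5-yl (2Z)-2-methylbut-2-enoate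
Conditions: NiBr2(dme) (30 mol%), chiral Ph-BOX (36 mol%), Mn powder (4 equiv), NaI (0.5 equiv), DMA/THF, slow addition of 27 to 0.002 M, 0 °C to rt
Reagents that add atoms: none
Why: Proposed new method: zerovalent nickel (from NiBr2(dme) and manganese) inserts into the C10–I bond with retention of the Z geometry, the alkenylnickel is reduced to the monovalent state and abstracts the C9 chlorine atom of the same molecule, so both C9 epimers of 27 give one planar α-acyloxy radical beside the metal; rebound gives a trivalent alkenyl(alkyl)nickel and reductive elimination forms the C9–C10 bond. The closest known reaction types are nickel/bis(oxazoline)-catalysed enantioconvergent couplings of racemic 1-haloalkyl esters and asymmetric reductive alkenyl–alkyl cross-electrophile couplings; neither has been shown to close a medium ring. The ten-membered ring is closed by C(sp2)–C(sp3) reductive elimination from an eleven-membered nickelacycle, not by radical addition to an alkene. The new C9 centre (9R) is set at radical capture and reductive elimination by the chiral ligand, whose enantiomer is to be chosen so that it is matched with the adjacent C8 silyloxy centre. Chemoselectivity (C–I before C–Cl) rests on the much faster insertion into the alkenyl iodide, and ring closure over dimerisation rests on slow addition to high dilution. The radical must be captured before it cyclises: attack on C13 is 5-endo and slow, but attack on C5 of the C4=C5 bond is a 5-exo closure and the real competitor; it is disfavoured because the radical is born next to nickel and because the two vicinal triethylsilyloxy groups prefer an anti arrangement that places C9 anti to C6 and away from C5.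

Step 18
Reactants: 28 (3aR,4S,5R,6Z,10E,11aS)-6,10-dimethyl-3-methylidene-2-oxo-3a,4-bis(triethylsilyloxy)-2,3,3a,4,5,8,9,11a-octahydrocyclodeca[b]furan-5-yl (2Z)-2-methylbut-2-enoate
Product: 29 (3aS,4S,5R,6Z,10E,11aS)-3a,4-dihydroxy-6,10-dimethyl-3-methylidene-2-oxo-2,3,3a,4,5,8,9,11a-octahydrocyclodeca[b]furan-5-yl (2Z)-2-methylbut-2-enoate
Conditions: HF·pyridine, pyridine, THF, 0 °C to rt
Reagents that add atoms: none
Why: Buffered fluoride desilylation removes the secondary and the tertiary triethylsilyl ether without base, so the angelate does not migrate to O8 and the lactone does not shift.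

## Compound list

1 | pent-4-yn-1-ol | C#CCCCO | starting material
2 | dimethylaluminium (E)-5-(dimethylalumanyl)-4-methylpent-4-en-1-olate | C/C(=C\[Al](C)C)CCCO[Al](C)C | intermediate
3 | (E)-5-iodo-4-methylpent-4-en-1-ol | C/C(=C\I)CCCO | intermediate
4 | [(4R)-2,2-dimethyl-1,3-dioxolan-4-yl]methanol | OC[C@@H]1COC(C)(C)O1 | starting material
5 | (4S)-2,2-dimethyl-1,3-dioxolane-4-carbaldehyde | O=C[C@@H]1COC(C)(C)O1 | intermediate
6 | (4R)-4-ethynyl-2,2-dimethyl-1,3-dioxolane | C#C[C@@H]1COC(C)(C)O1 | intermediate
7 | tert-butyl prop-2-enoate | C=CC(=O)OC(C)(C)C | starting material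
8 | tert-butyl 2,3-dibromopropanoate (racemic) | BrCC(Br)C(=O)OC(C)(C)C | intermediate
9 | tert-butyl 2-bromoprop-2-enoate | C=C(Br)C(=O)OC(C)(C)C | intermediate
10 | (4E)-7-[(4R)-2,2-dimethyl-1,3-dioxolan-4-yl]-4-methylhept-4-en-6-yn-1-ol | OCCC/C(C)=C/C#C[C@@H]1COC(C)(C)O1 | intermediate
11 | (4E,6E)-7-[(4S)-2,2-dimethyl-1,3-dioxolan-4-yl]-4-methyl-7-(tributylstannyl)hepta-4,6-dien-1-ol | OCCC/C(C)=C/C=C(/[Sn](CCCC)(CCCC)CCCC)[C@@H]1COC(C)(C)O1 | intermediate
12 | tert-butyl (3Z,5E)-3-[(4R)-2,2-dimethyl-1,3-dioxolan-4-yl]-9-hydroxy-6-methyl-2-methylidenenona-3,5-dienoate | C=C(C(=O)OC(C)(C)C)/C(=C/C=C(\C)CCCO)[C@@H]1COC(C)(C)O1 | intermediate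
13 | tert-butyl (3Z,5E)-3-[(4R)-2,2-dimethyl-1,3-dioxolan-4-yl]-6-methyl-2-methylidene-9-oxonona-3,5-dienoate | C=C(C(=O)OC(C)(C)C)/C(=C/C=C(\C)CCC=O)[C@@H]1COC(C)(C)O1 | intermediate
14 | ethyltriphenylphosphonium bromide | CC[P+](c1ccccc1)(c1ccccc1)c1ccccc1.[Br-] | starting material
15 | ethylidenetriphenylphosphorane | CC=P(c1ccccc1)(c1ccccc1)c1ccccc1 | intermediate
16 | (1-iodoethyl)triphenylphosphonium iodide | CC(I)[P+](c1ccccc1)(c1ccccc1)c1ccccc1.[I-] | intermediate
17 | (1-iodoethylidene)triphenylphosphorane | CC(I)=P(c1ccccc1)(c1ccccc1)c1ccccc1 | intermediate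
18 | tert-butyl (3Z,5E,9Z)-3-[(4R)-2,2-dimethyl-1,3-dioxolan-4-yl]-10-iodo-6-methyl-2-methylideneundeca-3,5,9-trienoate | C=C(C(=O)OC(C)(C)C)/C(=C/C=C(\C)CC/C=C(/C)I)[C@@H]1COC(C)(C)O1 | intermediate
19 | tert-butyl (3Z,5E,9Z)-3-[(1R)-1,2-dihydroxyethyl]-10-iodo-6-methyl-2-methylideneundeca-3,5,9-trienoate | C=C(C(=O)OC(C)(C)C)/C(=C/C=C(\C)CC/C=C(/C)I)[C@@H](O)CO | intermediate
20 | tert-butyl (3Z,5E,9Z)-3-[(1R)-1-hydroxy-2-(triethylsilyloxy)ethyl]-10-iodo-6-methyl-2-methylideneundeca-3,5,9-trienoate | C=C(C(=O)OC(C)(C)C)/C(=C/C=C(\C)CC/C=C(/C)I)[C@@H](O)CO[Si](CC)(CC)CC | intermediate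
21 | tert-butyl 2-[(2S,3R)-2-[(1S)-1-hydroxy-2-(triethylsilyloxy)ethyl]-3-[(1E,5Z)-6-iodo-2-methylhepta-1,5-dien-1-yl]oxiran-2-yl]prop-2-enoate | C=C(C(=O)OC(C)(C)C)[C@@]1([C@@H](O)CO[Si](CC)(CC)CC)O[C@@H]1/C=C(\C)CC/C=C(/C)I | intermediate
22 | (4S,5S)-4-hydroxy-4-[(1S)-1-hydroxy-2-(triethylsilyloxy)ethyl]-5-[(1E,5Z)-6-iodo-2-methylhepta-1,5-dien-1-yl]-3-methylideneoxolan-2-one | C=C1C(=O)O[C@@H](/C=C(\C)CC/C=C(/C)I)[C@@]1(O)[C@@H](O)CO[Si](CC)(CC)CC | intermediate
23 | (4R,5S)-4-[(1S)-1,2-bis(triethylsilyloxy)ethyl]-5-[(1E,5Z)-6-iodo-2-methylhepta-1,5-dien-1-yl]-3-methylidene-4-(triethylsilyloxy)oxolan-2-one | C=C1C(=O)O[C@@H](/C=C(\C)CC/C=C(/C)I)[C@@]1(O[Si](CC)(CC)CC)[C@@H](O[Si](CC)(CC)CC)CO[Si](CC)(CC)CC | intermediate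
24 | (2R)-2-[(2S,3R)-2-[(1E,5Z)-6-iodo-2-methylhepta-1,5-dien-1-yl]-4-methylidene-5-oxo-3-(triethylsilyloxy)oxolan-3-yl]-2-(triethylsilyloxy)acetaldehyde | C=C1C(=O)O[C@@H](/C=C(\C)CC/C=C(/C)I)[C@@]1(O[Si](CC)(CC)CC)[C@@H](O[Si](CC)(CC)CC)C=O | intermediate
25 | (2Z)-2-methylbut-2-enoic acid (angelic acid) | C/C=C(/C)C(=O)O | starting material
26 | (2Z)-2-methylbut-2-enoyl chloride | C/C=C(/C)C(=O)Cl | intermediate
27 | (2R)-1-chloro-2-[(2S,3R)-2-[(1E,5Z)-6-iodo-2-methylhepta-1,5-dien-1-yl]-4-methylidene-5-oxo-3-(triethylsilyloxy)oxolan-3-yl]-2-(triethylsilyloxy)ethyl (2Z)-2-methylbut-2-enoate, both C1 epimers | C=C1C(=O)O[C@@H](/C=C(\C)CC/C=C(/C)I)[C@@]1(O[Si](CC)(CC)CC)[C@@H](O[Si](CC)(CC)CC)C(Cl)OC(=O)/C(C)=C\C | intermediate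
28 | (3aR,4S,5R,6Z,10E,11aS)-6,10-dimethyl-3-methylidene-2-oxo-3a,4-bis(triethylsilyloxy)-2,3,3a,4,5,8,9,11a-octahydrocyclodeca[b]furan-5-yl (2Z)-2-methylbut-2-enoate | C=C1C(=O)O[C@H]2/C=C(\C)CC/C=C(/C)[C@@H](OC(=O)/C(C)=C\C)[C@H](O[Si](CC)(CC)CC)[C@@]12O[Si](CC)(CC)CC | intermediate
29 | (3aS,4S,5R,6Z,10E,11aS)-3a,4-dihydroxy-6,10-dimethyl-3-methylidene-2-oxo-2,3,3a,4,5,8,9,11a-octahydrocyclodeca[b]furan-5-yl (2Z)-2-methylbut-2-enoate | C=C1C(=O)O[C@H]2/C=C(\C)CC/C=C(/C)[C@@H](OC(=O)/C(C)=C\C)[C@H](O)[C@@]12O | target

## Step count and least certain steps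

Total: 18 steps. Longest linear sequence: 15 steps (steps 1, 4 to 14, 16, 17, 18; the branch from 4 through step 2 is equally long).

**Step 17 (key step, new method).**
- What may go wrong: the C9 radical may cyclise onto C5 (5-exo) or be reduced before it reaches nickel; chains may couple intermolecularly; the ligand may fail to override the substrate at C9; the alkenylnickel may lose its Z geometry.
- Fallback (known chemistry), from 24 back to 28: an intramolecular Nozaki–Hiyama–Kishi reaction of 24 (CrCl2, catalytic NiCl2, DMSO/THF, high dilution) joins C10 to the C9 carbonyl and gives the ring carbinol F1 as C9 epimers. The epimer with the target configuration is acylated with 26 (pyridine, CH2Cl2, 0 °C). The other is esterified with 25 under Mitsunobu conditions with inversion. Both give 28.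

**Step 5.**
- What may go wrong: poor regiocontrol of the tin–hydride addition (tin on C6 instead of C7), because conjugation with C4=C5 and the propargylic oxygen need not cooperate. Mo(CO)3(CNtBu)3 as catalyst is a variant of the same step.
- Fallback, from 10 back to 12: a nickel-catalysed reductive coupling of the 1,3-enyne 10 with tert-butyl glyoxylate (Ni(cod)2, trialkylphosphine, Et3B). The conjugated alkene directs C–C bond formation to the distal alkyne carbon C7 and hydrogen is delivered syn to C6. This gives the α-hydroxy ester F2. MnO2 oxidises its allylic carbinol to the α-keto ester F3, and Wittig methylenation (Ph3P=CH2) gives 12.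

**Step 11.**
- What may go wrong: poor facial selectivity and slow turnover, because 1,3-allylic strain from C5 (cis to C8) opposes the erythro mode that the tartrate and the C7 substituent favour.
- Fallback, from 20 back to 22: if 1,3-strain dominates, the C8 epimer is the substrate that sends oxygen to the required face. 20 is oxidised with MnO2 to the enone F4. Corey–Bakshi–Shibata reduction with the appropriate catalyst enantiomer gives the epimeric carbinol F5. Epoxidation with VO(acac)2/tBuOOH in the threo mode gives the epoxide F6, and camphorsulfonic acid gives the lactone F7. Oxidation of its C8 hydroxyl gives the ketone F8. Chelation-controlled reduction with Zn(BH4)2, with hydride coming from the face away from the C6 side chain, gives 22.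

**Step 16.**
- What may go wrong: acylative cleavage of the O8 silyl ether by the acid chloride/ZnCl2 pair, incomplete addition to the hindered aldehyde, or Z to E isomerisation of the acyl group.
- Fallback, from 24 back to 28: no halide is made at C9; 24 enters the chromium-mediated route described for step 17 through F1. No further compound arises.

## Further compounds

F1 | step 17 | (3aR,4S,6Z,10E,11aS)-5-hydroxy-6,10-dimethyl-3-methylidene-3a,4-bis(triethylsilyloxy)-3a,4,5,8,9,11a-hexahydrocyclodeca[b]furan-2(3H)-one, C5 epimers | C=C1C(=O)O[C@H]2/C=C(\C)CC/C=C(/C)C(O)[C@H](O[Si](CC)(CC)CC)[C@@]12O[Si](CC)(CC)CC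
F2 | step 5 | tert-butyl (3Z,5E)-3-[(4R)-2,2-dimethyl-1,3-dioxolan-4-yl]-2,9-dihydroxy-6-methylnona-3,5-dienoate, C2 epimers | OC(C(=O)OC(C)(C)C)/C(=C/C=C(\C)CCCO)[C@@H]1COC(C)(C)O1
F3 | step 5 | tert-butyl (3E,5E)-3-[(4R)-2,2-dimethyl-1,3-dioxolan-4-yl]-9-hydroxy-6-methyl-2-oxonona-3,5-dienoate | O=C(C(=O)OC(C)(C)C)/C(=C/C=C(\C)CCCO)[C@@H]1COC(C)(C)O1
F4 | step 11 | tert-butyl (3Z,5E,9Z)-10-iodo-6-methyl-2-methylidene-3-[2-(triethylsilyloxy)acetyl]undeca-3,5,9-trienoate | C=C(C(=O)OC(C)(C)C)/C(=C/C=C(\C)CC/C=C(/C)I)C(=O)CO[Si](CC)(CC)CC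
F5 | step 11 | tert-butyl (3Z,5E,9Z)-3-[(1S)-1-hydroxy-2-(triethylsilyloxy)ethyl]-10-iodo-6-methyl-2-methylideneundeca-3,5,9-trienoate | C=C(C(=O)OC(C)(C)C)/C(=C/C=C(\C)CC/C=C(/C)I)[C@H](O)CO[Si](CC)(CC)CC
F6 | step 11 | tert-butyl 2-[(2S,3R)-2-[(1R)-1-hydroxy-2-(triethylsilyloxy)ethyl]-3-[(1E,5Z)-6-iodo-2-methylhepta-1,5-dien-1-yl]oxiran-2-yl]prop-2-enoate | C=C(C(=O)OC(C)(C)C)[C@@]1([C@H](O)CO[Si](CC)(CC)CC)O[C@@H]1/C=C(\C)CC/C=C(/C)I
F7 | step 11 | (4S,5S)-4-hydroxy-4-[(1R)-1-hydroxy-2-(triethylsilyloxy)ethyl]-5-[(1E,5Z)-6-iodo-2-methylhepta-1,5-dien-1-yl]-3-methylideneoxolan-2-one | C=C1C(=O)O[C@@H](/C=C(\C)CC/C=C(/C)I)[C@@]1(O)[C@H](O)CO[Si](CC)(CC)CC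
F8 | step 11 | (4R,5S)-4-hydroxy-5-[(1E,5Z)-6-iodo-2-methylhepta-1,5-dien-1-yl]-3-methylidene-4-[2-(triethylsilyloxy)acetyl]oxolan-2-one | C=C1C(=O)O[C@@H](/C=C(\C)CC/C=C(/C)I)[C@@]1(O)C(=O)CO[Si](CC)(CC)CC
F0 | step 16 | none | none
A1 | alternative 1 | (2S,6R)-2-[(1E)-5-(tert-butyldimethylsilyloxy)-2-methylpent-1-en-1-yl]-6-hydroxy-6-methyl-2H-pyran-3(6H)-one (major anomer) | C[C@]1(O)C=CC(=O)[C@@H](O1)/C=C(\C)CCCO[Si](C)(C)C(C)(C)C
A2 | alternative 1 | (1S,2E)-6-(tert-butyldimethylsilyloxy)-3-methyl-1-(5-methylfuran-2-yl)hex-2-en-1-ol | Cc1ccc(o1)[C@@H](O)/C=C(\C)CCCO[Si](C)(C)C(C)(C)C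
A3 | alternative 2 | ten-membered (1(10)Z,4E)-dienyl C6 carbinol with 7-O-methoxymethyl, 8,9-O-isopropylidene, C11=C13 methylene and 12-O-tert-butyldimethylsilyl | C=C(CO[Si](C)(C)C(C)(C)C)[C@@]1(OCOC)[C@@H](O)/C=C(\C)CC/C=C(/C)[C@H]2OC(C)(C)O[C@H]12
A4 | alternative 2 | thirteen-membered cyclic ether O(C6)(C13) with C7 methoxymethyl enol ether (geometry to be set for the 7S centre), 8,9-O-isopropylidene and 12-O-tert-butyldimethylsilyl | COCOC1=C(CO[Si](C)(C)C(C)(C)C)COC/C=C(\C)CC/C=C(/C)[C@H]2OC(C)(C)O[C@H]12
A5 | alternative 3 | (1(10)Z,4E)-cyclodecadien-9-one with 7,8-O-isopropylidene, 6-O- and 12-O-tert-butyldimethylsilyl | C=C(CO[Si](C)(C)C(C)(C)C)[C@@]12OC(C)(C)O[C@H]2C(=O)/C(C)=C\CC/C(C)=C/[C@@H]1O[Si](C)(C)C(C)(C)C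
A6 | alternative 3 | trans-fused octalin with C9 tertiary hydroxyl, equatorial C5 mesylate, angular C4 methyl, C1=C10 alkene, 7,8-O-isopropylidene, 6-O- and 12-O-tert-butyldimethylsilyl | C=C(CO[Si](C)(C)C(C)(C)C)[C@@]12OC(C)(C)O[C@H]2[C@]3(O)C(C)=CCC[C@@]3(C)[C@H](OS(C)(=O)=O)[C@@H]1O[Si](C)(C)C(C)(C)C
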